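**Retrosynthetic overview**
1. Feature used: the carbocycle C4a–C5–C6–C7–C8–C8a is a fully substituted phloroglucinol, with O on C5, C7 and C8a, CH3 on C6 and C8, and acyl carbon C4 on C4a. It is the C-acylated (Claisen) form of a poly-β-carbonyl chain whose O-acylated form is a 2-pyranone.
2. Key disconnection C5–C6: the target is traced back to its constitutional isomer (C36H60O4), 7-ethyl-8-methyl-2-pentacosylpyrano[4,3-b]pyran-4,5-dione. In this isomer C5 is bound to ring oxygen O6 instead of to the ethyl CH2. A base-triggered O-to-C acyl transposition turns the 2-pyranone ring into the benzene ring.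
3. The bicycle is cut at C4–C4a and O1–C2. This gives hexacosanoylketene (from hexacosanoic acid and Meldrum's acid) and 6-ethyl-4-hydroxy-5-methyl-2-pyranone.
4. The pyranone comes from the dianion of methyl 3-oxopentanoate and a propionyl Weinreb amide, followed by enol lactonisation.
5. Ring order: 2-pyranone (step 2), 4-pyranone (step 4), then benzene by transmutation of the 2-pyranone (step 5). No protecting groups are used.

Key step: step 5

Remark: the target has no stereocentre and no stereogenic double bond, so it is achiral and the single-enantiomer requirement is met by constitution alone; the chain is read as n-pentacosyl (C25), so C2 plus the chain is a hexacosanoyl unit.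

**Step 1**
Reactants: 1 methyl 3-oxopentanoate; 2 N-methoxy-N-methylpropanamide
Product: 3 methyl 4-methyl-3,5-dioxoheptanoate
Conditions: LDA (2.1 equiv), THF, −78 → 0 °C; 2, −78 → 0 °C; aq. HCl
Reagents that add atoms: none
Why: Weiler-type γ-acylation of a β-keto ester dianion, in which the chelated tetrahedral adduct of the Weinreb amide should survive until the quench so that the acidic product cannot protonate unreacted dianion; the new C4 centre is enolisable, needs no control and becomes sp2 in step 2.

**Step 2**
Reactants: 3 methyl 4-methyl-3,5-dioxoheptanoate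
Product: 4 6-ethyl-4-hydroxy-5-methyl-2H-pyran-2-one
Conditions: DBU (1.2 equiv), PhMe, 110 °C; aq. HCl
Reagents that add atoms: none
Why: Base-mediated enol lactonisation of a 3,5-dioxo ester (6-exo-trig attack of the C5 enolate oxygen on the ester), the standard entry to 4-hydroxy-2-pyranones, driven by loss of methanol.

**Step 3**
Reactants: 5 hexacosanoic acid; 6 Meldrum's acid (2,2-dimethyl-1,3-dioxane-4,6-dione)
Product: 7 5-(1-hydroxyhexacosylidene)-2,2-dimethyl-1,3-dioxane-4,6-dione
Conditions: DCC, DMAP, CH2Cl2–THF, 0 → 25 °C
Reagents that add atoms: none
Why: Carbodiimide/DMAP C-acylation of Meldrum's acid, a standard way to turn a fatty acid into an acylketene precursor; the product is fully enolised.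

**Step 4**
Reactants: 4 6-ethyl-4-hydroxy-5-methyl-2H-pyran-2-one; 7 5-(1-hydroxyhexacosylidene)-2,2-dimethyl-1,3-dioxane-4,6-dione
Product: 10 7-ethyl-8-methyl-2-pentacosyl-4H,5H-pyrano[4,3-b]pyran-4,5-dione, via hexacosanoylketene 8 (not isolated), via C3-acylated pyranone 9 (not isolated)
Conditions: slow addition of 7 to 4, PhMe, 110 °C; DMAP (0.3 equiv), 110 °C; then TsOH·H2O (0.6 equiv), Dean–Stark
Reagents that add atoms: none
Why: Thermal retro-[4+2] fragmentation of the acyl Meldrum's acid releases acylketene 8, O-acylation of 4 is thermally reversible and DMAP relays the acyl group to C3, the only nucleophilic carbon of 4 (known O-to-C acyl migration of 4-hydroxy-2-pyranones), to give chelated tricarbonyl 9, whose 4-OH then adds to the chain ketone under acid and loses water (known cyclodehydration of 3-acetoacetyl-4-hydroxy-2-pyranones to pyrano[4,3-b]pyran-4,5-diones).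

**Step 5**
Reactants: 10 7-ethyl-8-methyl-2-pentacosyl-4H,5H-pyrano[4,3-b]pyran-4,5-dione
Product: 12 5,7-dihydroxy-6,8-dimethyl-2-pentacosyl-4H-chromen-4-one (CNP0340942.0), via dienylketene enolate 11 (not isolated)
Conditions: KHMDS (3.5 equiv), THF–PhMe (0.01 M), 0 → 65 °C; then 2 M HCl, THF–MeOH, 40 °C
Reagents that add atoms: none
Why: Proposed new method: KHMDS should remove a proton from the CH2 of the C7-ethyl group (vinylogous to C5=O and C4=O), and the resulting enol-ester enolate should expel its own enolate oxygen O6 (E1cB, equivalent to a retro-6π opening of the 2-pyranone) to give dienylketene enolate 11, whose carbon C6 then adds to ketene carbon C5; loss of the remaining C6–H to a second equivalent of base gives the aromatic bis-phenoxide and makes the sequence irreversible. The closest known reaction types are the alkoxide-induced rearrangement of enol lactones to cyclic 1,3-diketones (benzylidenephthalide to 2-arylindane-1,3-dione), the conversion of 6-alkyl-4-alkoxy-2-pyranones into phloroglucinol ethers, the E1cB cleavage of aryl acetoacetates through acylketenes, and the dienylketene closure that ends a Danheiser benzannulation, but none of them has been shown on a pyrano[4,3-b]pyran-4,5-dione. The one ring closed is the benzene ring C4a–C5–C6–C7–C8–C8a, by a 6π electrocyclisation (formally a 6-endo-dig attack of enolate carbon C6 on the ketene) that forms C5–C6 at the cost of C5–O6, while the 4-pyranone ring is carried through unchanged and O6 and the lactone oxygen become the 7-OH and 5-OH. No stereocentre is formed. The step needs C- over O-reclosure and ring-side over chain-side reactivity: O-reclosure only regenerates the anion of 10, the C8=C8a geometry inherited from the ring holds C7 and C4a cis so that C6 stays within reach of C5, and deprotonation at C1′ of the pentacosyl chain is a reversible dead end that high dilution keeps from condensing. A non-nucleophilic base leaves the 4-pyranone closed, so C3 and C4 stay masked and aldol-type closures to resorcylates are shut off, and because the two oxygens ortho to C4a are equivalent in the 2,4-dimethylphloroglucinol ring, any pyranone opened in transit should reclose on the acidic work-up to the same chromone.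

**Compound list**
1 | methyl 3-oxopentanoate | CCC(=O)CC(=O)OC | starting material
2 | N-methoxy-N-methylpropanamide | CCC(=O)N(C)OC | starting material
3 | methyl 4-methyl-3,5-dioxoheptanoate (racemic, C4 configurationally labile, keto–enol mixture) | CCC(=O)C(C)C(=O)CC(=O)OC | intermediate
4 | 6-ethyl-4-hydroxy-5-methyl-2H-pyran-2-one | CCC1=C(C)C(O)=CC(=O)O1 | intermediate
5 | hexacosanoic acid | CCCCCCCCCCCCCCCCCCCCCCCCCC(=O)O | starting material
6 | Meldrum's acid (2,2-dimethyl-1,3-dioxane-4,6-dione) | CC1(C)OC(=O)CC(=O)O1 | starting material
7 | 5-(1-hydroxyhexacosylidene)-2,2-dimethyl-1,3-dioxane-4,6-dione | CCCCCCCCCCCCCCCCCCCCCCCCCC(O)=C1C(=O)OC(C)(C)OC1=O | intermediate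
8 | hexacosanoylketene (3-oxooctacos-1-en-1-one), not isolated | CCCCCCCCCCCCCCCCCCCCCCCCCC(=O)C=C=O | intermediate
9 | 6-ethyl-4-hydroxy-5-methyl-3-(3-oxooctacosanoyl)-2H-pyran-2-one, not isolated | CCCCCCCCCCCCCCCCCCCCCCCCCC(=O)CC(=O)C1=C(O)C(C)=C(CC)OC1=O | intermediate
10 | 7-ethyl-8-methyl-2-pentacosyl-4H,5H-pyrano[4,3-b]pyran-4,5-dione | CCCCCCCCCCCCCCCCCCCCCCCCCC1=CC(=O)C2=C(O1)C(C)=C(CC)OC2=O | intermediate
11 | potassium enolate of 3-(oxomethylidene)-2-(3-oxopentan-2-ylidene)-6-pentacosyl-2,3-dihydro-4H-pyran-4-one (C7 cis to C4a on C8=C8a; enolate C6=C7 geometry open), not isolated | CC=C([O-])/C(C)=C1/OC(CCCCCCCCCCCCCCCCCCCCCCCCC)=CC(=O)C1=C=O.[K+] | intermediate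
12 | 5,7-dihydroxy-6,8-dimethyl-2-pentacosyl-4H-chromen-4-one (CNP0340942.0, achiral) | CCCCCCCCCCCCCCCCCCCCCCCCCc1cc(=O)c2c(O)c(C)c(O)c(C)c2o1 | target

**Total step count:** 5
**Longest linear sequence:** 4 (steps 1, 2, 4, 5)

**Steps most likely to fail**

Step 5 (labelled step).
- What may go wrong: the extended enolate may be too well stabilised to open to the ketene. Adventitious nucleophiles may open the 4-pyranone ring and release aldol-type closures. The chain-side carbanion may start intermolecular condensation.
- Fallback (known chemistry, with the benzene ring bought instead of made): it sets out from 7 and comes back at 12. Heating 7 in methanol traps the acylketene and should give methyl 3-oxooctacosanoate F1. F1 is then heated without catalyst at about 240 °C in diphenyl ether with purchased 2,4-dimethylbenzene-1,3,5-triol F2 (Mentzer pyrone synthesis). C-acylation at the only free ring carbon, followed by cyclodehydration onto either of the two equivalent ortho hydroxyls, should give 12.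

Step 4.
- What may go wrong: the acylketene may be lost to self-dimerisation. Alternatively, the O-acyl stage may not be relayed to carbon, so that the acid then closes the ring in the Pechmann sense.
- Fallback: it forms C2–C3 instead of C4–C4a, sets out from 4 and 5, and comes back at 9. Compound 4 is C-acetylated with acetic acid, DCC and DMAP in warm toluene (O-acylation followed by acyl migration) to give 3-acetyl-6-ethyl-4-hydroxy-5-methyl-2H-pyran-2-one F3. Compound 5 is esterified (MeOH, cat. H2SO4) to methyl hexacosanoate F4. The dianion of F3 (LDA, THF), used in excess so that it also serves as the base, undergoes Claisen condensation at the acetyl CH3 with F4 to give 9. Compound 9 is then cyclodehydrated with TsOH as in step 4.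

Step 1.
- What may go wrong: proton transfer from the amide to the dianion, together with slow attack of the secondary γ-carbanion, may stall the acylation.
- Fallback: it replaces the strongly basic dianion with a neutral bis(silyl enol ether), sets out from 1, and comes back at 3. Compound 1 is silylated (TMSCl, Et3N) to methyl 3-(trimethylsilyloxy)pent-2-enoate F5. F5 is then treated with LDA and TMSCl to give 1-methoxy-1,3-bis(trimethylsilyloxy)penta-1,3-diene F6. Mukaiyama-type γ-acylation of F6 with propionyl chloride (CH2Cl2, −78 → 20 °C), followed by aqueous work-up, should give 3.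

**Further compounds**
F1 | step 5 | methyl 3-oxooctacosanoate | CCCCCCCCCCCCCCCCCCCCCCCCCC(=O)CC(=O)OC
F2 | step 5 | 2,4-dimethylbenzene-1,3,5-triol (purchased) | Cc1c(O)cc(O)c(C)c1O
F3 | step 4 | 3-acetyl-6-ethyl-4-hydroxy-5-methyl-2H-pyran-2-one | CCC1=C(C)C(O)=C(C(C)=O)C(=O)O1
F4 | step 4 | methyl hexacosanoate | CCCCCCCCCCCCCCCCCCCCCCCCCC(=O)OC
F5 | step 1 | methyl 3-(trimethylsilyloxy)pent-2-enoate (E/Z mixture) | CCC(O[Si](C)(C)C)=CC(=O)OC
F6 | step 1 | 1-methoxy-1,3-bis(trimethylsilyloxy)penta-1,3-diene (isomer mixture) | CC=C(O[Si](C)(C)C)C=C(OC)O[Si](C)(C)C
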